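Ring C (the pyranone) is cut at O1–C2 and C4–C4a. This exposes a 1,3-dinucleophile on ring A (the phenoxide oxygen O1 and its ortho carbon C4a, masked as an aryl bromide) and a 1,3-dielectrophile holding C2, C3 and C4: an enantiopure (R)-4-aryl-β-lactone. In one pot the phenoxide opens the lactone at its benzylic carbon with inversion, which makes O1–C2 and sets (2S); bromine–lithium exchange then closes ring C on the liberated carboxylate, which makes C4–C4a. The step exploits the β-aryloxy ketone array O1–C2–C3–C4 of ring C and the ortho relation of O1 and C4a on the symmetric phloroglucinol ring A.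

Key step: step 9

Remark: atoms are numbered as in the flavanone (O1, C2, C3, C4, C4a, C5 to C8, C8a). Ar stands for 4-methoxy-3-(methoxymethoxy)-5-(3-methylbut-2-en-1-yl)phenyl. Compounds 1, 5 and 10 are assumed to be purchasable.

Step 1
Reactants: 1 3-bromo-4,5-dihydroxybenzaldehyde
Product: 2 3-bromo-5-hydroxy-4-methoxybenzaldehyde
Conditions: MeI (1.05 equiv), Li2CO3, DMF, 45 °C
Reagents that add atoms: iodomethane, CI
Why: Williamson ether synthesis on the monoanion; the 4-hydroxyl, para to the formyl group and ortho to bromine, is the most acidic, so its phenoxide should be methylated selectively.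

Step 2
Reactants: 2 3-bromo-5-hydroxy-4-methoxybenzaldehyde
Product: 3 3-bromo-4-methoxy-5-(methoxymethoxy)benzaldehyde
Conditions: MOMCl, iPr2NEt, CH2Cl2, 0 °C → rt
Reagents that add atoms: chloromethyl methyl ether, COCCl
Why: O-alkylation of the remaining phenol to its MOM acetal removes the acidic proton before the enolate and organolithium steps.

Step 3
Reactants: 3 3-bromo-4-methoxy-5-(methoxymethoxy)benzaldehyde
Product: 4 4-methoxy-3-(methoxymethoxy)-5-(3-methylbut-2-en-1-yl)benzaldehyde (ArCHO)
Conditions: tributyl(3-methylbut-2-en-1-yl)stannane, Pd(PPh3)4 (5 mol %), DMF, 95 °C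
Reagents that add atoms: tributyl(3-methylbut-2-en-1-yl)stannane, CCCC[Sn](CCCC)(CCCC)CC=C(C)C
Why: Migita–Kosugi–Stille coupling; oxidative addition of the aryl bromide to zerovalent palladium, allyl transfer from tin and reductive elimination at the less substituted allyl terminus should give the linear prenyl arene.

Step 4
Reactants: 4 ArCHO; 5 (R)-2-hydroxy-1,2,2-triphenylethyl acetate ((R)-HYTRA)
Product: 7 (R)-2-hydroxy-1,2,2-triphenylethyl (R)-3-hydroxy-3-Ar-propanoate, via dilithium enolate 6 (not isolated)
Conditions: 5, LDA (2.2 equiv), THF, −78 → 0 °C; then 4, THF/2-methylbutane, −125 °C; NH4Cl (aq); recrystallization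
Reagents that add atoms: none
Why: HYTRA acetate aldol; the dilithium enolate of the (R)-auxiliary should add to the aldehyde face that gives the (R)-carbinol, as it does with other aldehydes, and the minor diastereomer is removed by recrystallization of the adduct.

Step 5
Reactants: 7 (R)-2-hydroxy-1,2,2-triphenylethyl (R)-3-hydroxy-3-Ar-propanoate
Product: 8 (R)-3-hydroxy-3-Ar-propanoic acid
Conditions: KOH, MeOH/H2O, 60 °C; then KHSO4 (aq), 0 °C
Reagents that add atoms: potassium hydroxide, [K+].[OH-]
Why: Saponification of the auxiliary ester releases the β-hydroxy acid without touching the carbinol centre and returns the auxiliary diol.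

Step 6
Reactants: 8 (R)-3-hydroxy-3-Ar-propanoic acid
Product: 9 (R)-4-Ar-oxetan-2-one
Conditions: PhSO2Cl (2 equiv), pyridine, 0 °C
Reagents that add atoms: none
Why: β-Lactonization by carboxyl activation; the mixed carboxylic–sulfonic anhydride is closed by the hydroxyl, so the C–O bond at the stereocenter is not broken and (R) is retained.

Step 7
Reactants: 10 phloroglucinol
Product: 11 3,5-bis(methoxymethoxy)phenol
Conditions: MOMCl (2.0 equiv), iPr2NEt (2.2 equiv), DMF, 0 °C → rt
Reagents that add atoms: chloromethyl methyl ether, COCCl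
Why: Statistical acetal protection of the threefold-symmetric triol; the bis-ether is separated by chromatography and the mono- and tris-ethers can be recycled.

Step 8
Reactants: 11 3,5-bis(methoxymethoxy)phenol
Product: 12 2-bromo-3,5-bis(methoxymethoxy)phenol
Conditions: NBS (1.0 equiv), iPr2NH (10 mol %), CH2Cl2, −78 → 0 °C
Reagents that add atoms: N-bromosuccinimide, O=C1CCC(=O)N1Br
Why: Electrophilic aromatic bromination; amine-mediated delivery of bromine through the hydrogen-bonded phenol should favour the position ortho to the free hydroxyl over the more hindered position between the two MOM ethers.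

Step 9
Reactants: 12 2-bromo-3,5-bis(methoxymethoxy)phenol; 9 (R)-4-Ar-oxetan-2-one
Product: 17 (S)-5,7-bis(methoxymethoxy)-2-Ar-chroman-4-one, via sodium phenolate 13 (not isolated), via ring-opened carboxylate 14 (not isolated), via aryllithium 15 (not isolated), via gem-diolate 16 (not isolated)
Conditions: 12, NaH (1.0 equiv), 15-crown-5, THF, 0 °C; 9, 0 → 40 °C; then t-BuLi (2.1 equiv), −95 → −20 °C; AcOH, −78 °C
Reagents that add atoms: none
Why: Sodium phenolate 13 attacks the benzylic ring carbon of β-lactone 9 with alkyl–oxygen cleavage (SN2), which forms O1–C2 and unveils carboxylate 14; tert-butyllithium then effects bromine–lithium exchange to aryllithium 15, whose attack on the carboxylate forms C4–C4a and gives gem-diolate 16, which collapses to the ketone only on acidic quench. The closest known reaction types are the phenoxide opening of β-lactones at the alkyl carbon and the Parham cyclization of ortho-bromoaryl alkanoate salts, run here in one pot as a formal [3+3] annulation. The only ring closed is the pyranone ring C, by 6-exo-trig anionic acylation. C2 is controlled by the (R) configuration of 9 through inversion in the SN2 opening, which gives (2S), and it should not be scrambled afterwards because C4 stays masked as the gem-diolate, so no enolizable β-aryloxy ketone meets base. The step needs alkyl–oxygen rather than acyl–oxygen cleavage, O- rather than C-alkylation and no elimination; the crown-ether-separated phenoxide, the reversibility of any acyl attack and a benzylic carbon that ionizes poorly (the 4-methoxy group is twisted out of conjugation by its two ortho neighbours) should secure this. Exchange at bromine is much faster at −95 °C than deprotonation at the prenyl CH2 or at C2–H, which secures the site of metalation.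

Step 10
Reactants: 17 (S)-5,7-bis(methoxymethoxy)-2-Ar-chroman-4-one
Product: 18 (2S)-5,7-dihydroxy-2-[3-hydroxy-4-methoxy-5-(3-methylbut-2-en-1-yl)phenyl]chroman-4-one
Conditions: 3 M HCl (aq), MeOH, 40 °C
Reagents that add atoms: none
Why: Acid-catalysed transacetalization to dimethoxymethane frees the three phenols; the prenyl group has no ortho hydroxyl to cyclize onto and mild acid should not open the pyranone ring, so (2S) is kept.

Compound list
1 | 3-bromo-4,5-dihydroxybenzaldehyde | O=Cc1cc(O)c(O)c(Br)c1 | starting material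
2 | 3-bromo-5-hydroxy-4-methoxybenzaldehyde | O=Cc1cc(O)c(OC)c(Br)c1 | intermediate
3 | 3-bromo-4-methoxy-5-(methoxymethoxy)benzaldehyde | O=Cc1cc(OCOC)c(OC)c(Br)c1 | intermediate
4 | 4-methoxy-3-(methoxymethoxy)-5-(3-methylbut-2-en-1-yl)benzaldehyde | O=Cc1cc(OCOC)c(OC)c(CC=C(C)C)c1 | intermediate
5 | (R)-2-hydroxy-1,2,2-triphenylethyl acetate ((R)-HYTRA) | CC(=O)O[C@H](c1ccccc1)C(O)(c1ccccc1)c1ccccc1 | starting material
6 | dilithium enolate of (R)-HYTRA | [Li+].[Li+].C=C([O-])O[C@H](c1ccccc1)C([O-])(c1ccccc1)c1ccccc1 | intermediate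
7 | (R)-2-hydroxy-1,2,2-triphenylethyl (R)-3-hydroxy-3-[4-methoxy-3-(methoxymethoxy)-5-(3-methylbut-2-en-1-yl)phenyl]propanoate | O=C(C[C@@H](O)c1cc(OCOC)c(OC)c(CC=C(C)C)c1)O[C@H](c1ccccc1)C(O)(c1ccccc1)c1ccccc1 | intermediate
8 | (R)-3-hydroxy-3-[4-methoxy-3-(methoxymethoxy)-5-(3-methylbut-2-en-1-yl)phenyl]propanoic acid | OC(=O)C[C@@H](O)c1cc(OCOC)c(OC)c(CC=C(C)C)c1 | intermediate
9 | (R)-4-[4-methoxy-3-(methoxymethoxy)-5-(3-methylbut-2-en-1-yl)phenyl]oxetan-2-one | O=C1C[C@H](c2cc(OCOC)c(OC)c(CC=C(C)C)c2)O1 | intermediate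
10 | phloroglucinol (benzene-1,3,5-triol) | Oc1cc(O)cc(O)c1 | starting material
11 | 3,5-bis(methoxymethoxy)phenol | Oc1cc(OCOC)cc(OCOC)c1 | intermediate
12 | 2-bromo-3,5-bis(methoxymethoxy)phenol | Oc1cc(OCOC)cc(OCOC)c1Br | intermediate
13 | sodium 2-bromo-3,5-bis(methoxymethoxy)phenolate | [Na+].[O-]c1cc(OCOC)cc(OCOC)c1Br | intermediate
14 | sodium (S)-3-[2-bromo-3,5-bis(methoxymethoxy)phenoxy]-3-[4-methoxy-3-(methoxymethoxy)-5-(3-methylbut-2-en-1-yl)phenyl]propanoate | [Na+].[O-]C(=O)C[C@H](Oc1cc(OCOC)cc(OCOC)c1Br)c1cc(OCOC)c(OC)c(CC=C(C)C)c1 | intermediate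
15 | sodium (S)-3-[2-lithio-3,5-bis(methoxymethoxy)phenoxy]-3-[4-methoxy-3-(methoxymethoxy)-5-(3-methylbut-2-en-1-yl)phenyl]propanoate | [Na+].[O-]C(=O)C[C@H](Oc1cc(OCOC)cc(OCOC)c1[Li])c1cc(OCOC)c(OC)c(CC=C(C)C)c1 | intermediate
16 | lithium sodium (S)-5,7-bis(methoxymethoxy)-2-[4-methoxy-3-(methoxymethoxy)-5-(3-methylbut-2-en-1-yl)phenyl]chromane-4,4-diolate | [Li+].[Na+].[O-]C1([O-])C[C@@H](c2cc(OCOC)c(OC)c(CC=C(C)C)c2)Oc2cc(OCOC)cc(OCOC)c12 | intermediate
17 | (S)-5,7-bis(methoxymethoxy)-2-[4-methoxy-3-(methoxymethoxy)-5-(3-methylbut-2-en-1-yl)phenyl]chroman-4-one | COc1c(OCOC)cc([C@@H]2CC(=O)c3c(OCOC)cc(OCOC)cc3O2)cc1CC=C(C)C | intermediate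
18 | (2S)-5,7-dihydroxy-2-[3-hydroxy-4-methoxy-5-(3-methylbut-2-en-1-yl)phenyl]chroman-4-one | COc1c(O)cc([C@@H]2CC(=O)c3c(O)cc(O)cc3O2)cc1CC=C(C)C | target

Total step count: 10. Longest linear sequence: 8 steps (steps 1 to 6, 9 and 10); steps 7 and 8 make the ring A partner.

Steps most likely to fail

Step 9. Three processes may intervene: acyl–oxygen cleavage of the lactone, base-induced elimination to the cinnamate during the phenoxide opening, or protonation of the aryllithium before it closes on the carboxylate. The fallback makes the two bonds in two separate, known operations; it sets out from 8 and 12 and comes back at 17. Acid 8 is coupled with N,O-dimethylhydroxylamine hydrochloride (EDC·HCl, HOBt, iPr2NEt, CH2Cl2) to the (R)-Weinreb amide F1. Mitsunobu etherification of F1 with phenol 12 (PPh3, DIAD, toluene, 0 °C) should give the (S)-aryl ether F2 with inversion. Treatment with t-BuLi (2 equiv, THF, −95 °C) generates the aryllithium F3, which closes in a Parham cyclization to the chelated tetrahedral lithium alkoxide F4. Mild acidic quench then releases 17.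

Step 6. Sulfonylation of the benzylic hydroxyl in place of the carboxyl group, followed by decarboxylative elimination to the styrene, or loss of carbon dioxide from the lactone on isolation, may take over. The fallback sets out from aldehyde 4 and comes back at 9, which also bypasses steps 4 and 5. It is a cinchona-alkaloid-catalysed ketene–aldehyde [2+2] cycloaddition: ketene F5 is generated in the flask from acetyl chloride and iPr2NEt and adds to 4 in the presence of O-trimethylsilylquinine (10 mol %) and LiClO4 in CH2Cl2/Et2O at −78 °C. If the quinine-derived catalyst delivers the wrong antipode, its quinidine-derived pseudoenantiomer is used so that the (R)-lactone is obtained.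

Step 8. Bromination at the position para to the hydroxyl, or double bromination, may compete. The fallback needs no halogen; it sets out from 11 and 9 and comes back at 17. The sodium phenolate F6 (from 11, NaH, 15-crown-5, THF) opens lactone 9 as in step 9 and gives, after acidification, the (S)-acid F7. Trifluoroacetic anhydride (CH2Cl2, 0 °C) converts F7 into the mixed anhydride F8, which should undergo intramolecular Friedel–Crafts acylation at either of the two equivalent positions ortho to the ether oxygen to give 17.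

Further compounds
F1 | step 9 | (R)-3-hydroxy-N-methoxy-N-methyl-3-[4-methoxy-3-(methoxymethoxy)-5-(3-methylbut-2-en-1-yl)phenyl]propanamide | CON(C)C(=O)C[C@@H](O)c1cc(OCOC)c(OC)c(CC=C(C)C)c1
F2 | step 9 | (S)-3-[2-bromo-3,5-bis(methoxymethoxy)phenoxy]-N-methoxy-N-methyl-3-[4-methoxy-3-(methoxymethoxy)-5-(3-methylbut-2-en-1-yl)phenyl]propanamide | CON(C)C(=O)C[C@H](Oc1cc(OCOC)cc(OCOC)c1Br)c1cc(OCOC)c(OC)c(CC=C(C)C)c1
F3 | step 9 | (S)-3-[2-lithio-3,5-bis(methoxymethoxy)phenoxy]-N-methoxy-N-methyl-3-[4-methoxy-3-(methoxymethoxy)-5-(3-methylbut-2-en-1-yl)phenyl]propanamide | CON(C)C(=O)C[C@H](Oc1cc(OCOC)cc(OCOC)c1[Li])c1cc(OCOC)c(OC)c(CC=C(C)C)c1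
F4 | step 9 | lithium (2S)-4-[methoxy(methyl)amino]-5,7-bis(methoxymethoxy)-2-[4-methoxy-3-(methoxymethoxy)-5-(3-methylbut-2-en-1-yl)phenyl]chroman-4-olate (C4 configuration not defined) | [Li+].CON(C)C1([O-])C[C@@H](c2cc(OCOC)c(OC)c(CC=C(C)C)c2)Oc2cc(OCOC)cc(OCOC)c12
F5 | step 6 | ketene | C=C=O
F6 | step 8 | sodium 3,5-bis(methoxymethoxy)phenolate | [Na+].[O-]c1cc(OCOC)cc(OCOC)c1
F7 | step 8 | (S)-3-[3,5-bis(methoxymethoxy)phenoxy]-3-[4-methoxy-3-(methoxymethoxy)-5-(3-methylbut-2-en-1-yl)phenyl]propanoic acid | OC(=O)C[C@H](Oc1cc(OCOC)cc(OCOC)c1)c1cc(OCOC)c(OC)c(CC=C(C)C)c1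
F8 | step 8 | (S)-3-[3,5-bis(methoxymethoxy)phenoxy]-3-[4-methoxy-3-(methoxymethoxy)-5-(3-methylbut-2-en-1-yl)phenyl]propanoic trifluoroacetic anhydride | O=C(C[C@H](Oc1cc(OCOC)cc(OCOC)c1)c1cc(OCOC)c(OC)c(CC=C(C)C)c1)OC(=O)C(F)(F)F
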